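**Retrosynthetic overview**
- The target is oxolane ring B (O1; C2 bearing trimethoxyphenyl ring C; C3 bearing CH2OH; C4 bearing CH2–guaiacyl ring A; C5). It is (2S,3R,4R), so C2/C3 are trans and C3/C4 are cis.
- Enabling feature: C2 of ring B is both α to O1 and γ to the hydroxyl oxygen of the C3 side chain. The array O1–C2(Ar)–C3(H)–CH2OH is therefore the retron of aryl addition plus hydride relay on the flat unit O1–C2=C3–CH2OH, an enol ether that is also an allylic alcohol.
- Key disconnection, C2–C(ipso) of ring C: boronic acid 12 plus dihydrofuranylmethanol 11, whose only stereocentre (C4) sets C2 and C3.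
- 11 comes from lactone-ester 7 (lactone C=O becomes C2–H, ester becomes CH2OH). 7 is cut at CH2–C(ipso) of ring A into aryl Grignard 6 and cyclopropane-fused lactone 5, which is made from (R)-epichlorohydrin and di-tert-butyl malonate.
- Ring order: rings A and C are bought. Ring B is closed first as a γ-lactone together with a temporary cyclopropane (step 2), the cyclopropane is opened (step 3), ring B becomes a dihydrofuran (step 5), and it is saturated in the key step.

Key step: step 7

Remark: ring B keeps the numbering O1, C2, C3, C4, C5 of the target in all compounds from 7 on. Compounds 8 and 9 are mixtures at C2 and C3, which does not matter because both carbons become sp2 in 10. TIPS = triisopropylsilyl.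

Step 1
Reactants: 1 4-bromo-2-methoxyphenol
Product: 2 (4-bromo-2-methoxyphenoxy)triisopropylsilane
Conditions: TIPSCl, imidazole, DMF, rt
Reagents that add atoms: triisopropylsilyl chloride, CC(C)[Si](Cl)(C(C)C)C(C)C
Why: Standard O-silylation of a phenol; the bulky aryl silyl ether should survive Grignard, aluminium hydride, amine base and palladium conditions and is removed at the end with fluoride, which leaves the benzylic C2–O1 bond alone.

Step 2
Reactants: 3 (R)-epichlorohydrin; 4 di-tert-butyl malonate
Product: 5 tert-butyl (1R,5R)-2-oxo-3-oxabicyclo[3.1.0]hexane-1-carboxylate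
Conditions: KOtBu (1.05 equiv), t-BuOH, rt, then reflux
Reagents that add atoms: none
Why: Malonate double alkylation and lactonisation cascade (epoxide opening at the terminal carbon, re-closure of the alkoxide onto the chloromethyl carbon, 3-exo-tet opening of the new epoxide by the malonate carbanion with inversion, lactonisation onto the cis ester), in which C5 (later C4 of the target) derives from 3 and C1 is fixed because only a cis-fused lactone can form.

Step 3
Reactants: 2 (4-bromo-2-methoxyphenoxy)triisopropylsilane; 5 tert-butyl (1R,5R)-2-oxo-3-oxabicyclo[3.1.0]hexane-1-carboxylate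
Product: 7 tert-butyl (3R,4R)-4-[3-methoxy-4-(triisopropylsilyloxy)benzyl]-2-oxooxolane-3-carboxylate, via arylmagnesium bromide 6 (not isolated)
Conditions: 2, Mg, THF, reflux; then CuI (20 mol %), 5, THF, −30 °C to 0 °C; 1 M HCl, 0 °C
Reagents that add atoms: magnesium, [Mg] (its atom is held only in intermediate 6)
Why: Copper-catalysed homoconjugate addition of an aryl Grignard reagent to a doubly activated cyclopropane, in which SN2-type attack at the unsubstituted cyclopropane CH2 expels the stabilised lactone-ester enolate, so the stereocentre is untouched and becomes C4 (R), while the labile C3 settles trans and is erased in step 5.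

Step 4
Reactants: 7 tert-butyl (3R,4R)-4-[3-methoxy-4-(triisopropylsilyloxy)benzyl]-2-oxooxolane-3-carboxylate
Product: 8 tert-butyl (4R)-2-hydroxy-4-[3-methoxy-4-(triisopropylsilyloxy)benzyl]oxolane-3-carboxylate (lactol)
Conditions: i-Bu2AlH (1.2 equiv), CH2Cl2, −78 °C; MeOH, then aq potassium sodium tartrate
Reagents that add atoms: none
Why: Partial reduction of a lactone to a lactol, in which the unhindered lactone carbonyl should be attacked faster than the tert-butyl ester and the tetrahedral aluminate persists at −78 °C until work-up; the new C2 centre is a mixture that vanishes in step 5.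

Step 5
Reactants: 8 tert-butyl (4R)-2-hydroxy-4-[3-methoxy-4-(triisopropylsilyloxy)benzyl]oxolane-3-carboxylate
Product: 10 tert-butyl (4R)-4-[3-methoxy-4-(triisopropylsilyloxy)benzyl]-4,5-dihydrofuran-3-carboxylate, via anomeric mesylate 9 (not isolated)
Conditions: MsCl, Et3N, CH2Cl2, −20 °C to rt
Reagents that add atoms: methanesulfonyl chloride, CS(=O)(=O)Cl (its atoms are held only in intermediate 9)
Why: Mesylation and elimination of a lactol (glycal-type enol ether synthesis), here an easy E1cB-like loss because C3–H is α to the ester, and mesylation of the open hydroxymethylene tautomer at either oxygen would lead to the same β-alkoxyacrylate by ring closure.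

Step 6
Reactants: 10 tert-butyl (4R)-4-[3-methoxy-4-(triisopropylsilyloxy)benzyl]-4,5-dihydrofuran-3-carboxylate
Product: 11 {(4R)-4-[3-methoxy-4-(triisopropylsilyloxy)benzyl]-4,5-dihydrofuran-3-yl}methanol
Conditions: i-Bu2AlH (3 equiv), CH2Cl2, −78 °C to −20 °C; aq potassium sodium tartrate; Et3N-washed silica
Reagents that add atoms: none
Why: 1,2-Reduction of an α,β-unsaturated ester to the allylic alcohol; the product is the furanoid counterpart of a 2-C-hydroxymethyl glycal, a known isolable class that only needs acid-free work-up.

Step 7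
Reactants: 11 {(4R)-4-[3-methoxy-4-(triisopropylsilyloxy)benzyl]-4,5-dihydrofuran-3-yl}methanol; 12 (3,4,5-trimethoxyphenyl)boronic acid
Product: 14 {(2S,3R,4R)-4-[3-methoxy-4-(triisopropylsilyloxy)benzyl]-2-(3,4,5-trimethoxyphenyl)oxolan-3-yl}methanol, via aldehyde 13 (not isolated)
Conditions: 12 (2.5 equiv), Pd(MeCN)2(OTs)2 (8 mol %), Cu(OTf)2 (8 mol %), 4,4-dimethyl-2-(pyridin-2-yl)-4,5-dihydrooxazole (18 mol %), 3 Å MS, O2 (1 atm), DMF, rt; then N2 purge, MeOH, NaBH4, 0 °C
Reagents that add atoms: none
Why: Proposed new method: boron-to-palladium transmetalation gives a cationic aryl complex of divalent palladium that binds the C2=C3 enol ether of 11 and inserts syn with aryl going to C2 and palladium to C3, then shuttles hydride (β-hydride elimination from the exocyclic CH2OH, re-insertion of the same Pd–H at C3 on the same face) and releases aldehyde 13 by proton loss from the α-hydroxyalkyl palladium species, zerovalent palladium being reoxidised by O2/Cu(OTf)2 and 13 being reduced by NaBH4 in the same flask. The closest known reaction types are the redox-relay Heck coupling of acyclic trisubstituted allylic alcohols (which sets vicinal stereocentres by this same suprafacial hydride shuttle), the α-selective Heck coupling of acyclic enol ethers and the Heck C-arylation of furanoid glycals, and what is new is their union on a cyclic enol ether that carries the carbinol on its β-carbon. The step closes no ring; it saturates ring B, which is already in place. C2 (S) is controlled by the C4 stereocentre, because the bulky palladium must bond to C3 next to C4 and so takes the alkene face anti to the C4 arylmethyl group as in glycal arylations, and C3 (R in 14) needs no control element of its own, because aryl and hydride both arrive on the palladium face and push the C3 carbon substituent to the other face, trans to the aryl group and cis to the arylmethyl group, which is the contra-steric relation the target demands. Regioselectivity of insertion is secured by O1, which makes C2 the electrophilic alkene carbon, and by the known preference for coupling distal to the hydroxyl, both of which point to C2. The direction of β-hydride elimination is secured because C2–H lies anti to palladium, the carbinol C–H is the most hydridic and aldehyde release is irreversible, whereas elimination toward C4–H stays reversible as long as the chelating pyridine-oxazoline keeps the alkene on palladium, and the epimerisable β-alkoxy aldehyde 13 is spared enolisation by immediate reduction.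

Step 8
Reactants: 14 {(2S,3R,4R)-4-[3-methoxy-4-(triisopropylsilyloxy)benzyl]-2-(3,4,5-trimethoxyphenyl)oxolan-3-yl}methanol
Product: 15 4-{[(3R,4R,5S)-4-(hydroxymethyl)-5-(3,4,5-trimethoxyphenyl)oxolan-3-yl]methyl}-2-methoxyphenol (target)
Conditions: TBAF, AcOH (1:1), THF, 0 °C
Reagents that add atoms: none
Why: Fluoride cleavage of an aryl silyl ether under acetic acid buffering, which avoids acid, strong base and hydrogenolysis and so should neither open nor epimerise the benzylic C2–O1 bond.

**Compound list**
1 | 4-bromo-2-methoxyphenol | COc1cc(Br)ccc1O | starting material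
2 | (4-bromo-2-methoxyphenoxy)triisopropylsilane | COc1cc(Br)ccc1O[Si](C(C)C)(C(C)C)C(C)C | intermediate
3 | (R)-epichlorohydrin | ClC[C@H]1CO1 | starting material
4 | di-tert-butyl malonate | CC(C)(C)OC(=O)CC(=O)OC(C)(C)C | starting material
5 | tert-butyl (1R,5R)-2-oxo-3-oxabicyclo[3.1.0]hexane-1-carboxylate | O=C1OC[C@@H]2C[C@]12C(=O)OC(C)(C)C | intermediate
6 | [3-methoxy-4-(triisopropylsilyloxy)phenyl]magnesium bromide | COc1cc([Mg]Br)ccc1O[Si](C(C)C)(C(C)C)C(C)C | intermediate
7 | tert-butyl (3R,4R)-4-[3-methoxy-4-(triisopropylsilyloxy)benzyl]-2-oxooxolane-3-carboxylate (trans, C3 labile) | COc1cc(C[C@H]2COC(=O)[C@@H]2C(=O)OC(C)(C)C)ccc1O[Si](C(C)C)(C(C)C)C(C)C | intermediate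
8 | tert-butyl (4R)-2-hydroxy-4-[3-methoxy-4-(triisopropylsilyloxy)benzyl]oxolane-3-carboxylate (mixture at C2 and C3) | COc1cc(C[C@H]2COC(O)C2C(=O)OC(C)(C)C)ccc1O[Si](C(C)C)(C(C)C)C(C)C | intermediate
9 | tert-butyl (4R)-2-(methylsulfonyloxy)-4-[3-methoxy-4-(triisopropylsilyloxy)benzyl]oxolane-3-carboxylate (mixture at C2 and C3) | COc1cc(C[C@H]2COC(OS(C)(=O)=O)C2C(=O)OC(C)(C)C)ccc1O[Si](C(C)C)(C(C)C)C(C)C | intermediate
10 | tert-butyl (4R)-4-[3-methoxy-4-(triisopropylsilyloxy)benzyl]-4,5-dihydrofuran-3-carboxylate | COc1cc(C[C@H]2COC=C2C(=O)OC(C)(C)C)ccc1O[Si](C(C)C)(C(C)C)C(C)C | intermediate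
11 | {(4R)-4-[3-methoxy-4-(triisopropylsilyloxy)benzyl]-4,5-dihydrofuran-3-yl}methanol | COc1cc(C[C@H]2COC=C2CO)ccc1O[Si](C(C)C)(C(C)C)C(C)C | intermediate
12 | (3,4,5-trimethoxyphenyl)boronic acid | COc1cc(B(O)O)cc(OC)c1OC | starting material
13 | (2S,3S,4R)-4-[3-methoxy-4-(triisopropylsilyloxy)benzyl]-2-(3,4,5-trimethoxyphenyl)oxolane-3-carbaldehyde | COc1cc(C[C@H]2CO[C@H](c3cc(OC)c(OC)c(OC)c3)[C@H]2C=O)ccc1O[Si](C(C)C)(C(C)C)C(C)C | intermediate
14 | {(2S,3R,4R)-4-[3-methoxy-4-(triisopropylsilyloxy)benzyl]-2-(3,4,5-trimethoxyphenyl)oxolan-3-yl}methanol | COc1cc(C[C@H]2CO[C@H](c3cc(OC)c(OC)c(OC)c3)[C@H]2CO)ccc1O[Si](C(C)C)(C(C)C)C(C)C | intermediate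
15 | 4-{[(3R,4R,5S)-4-(hydroxymethyl)-5-(3,4,5-trimethoxyphenyl)oxolan-3-yl]methyl}-2-methoxyphenol | COc1cc(C[C@H]2CO[C@H](c3cc(OC)c(OC)c(OC)c3)[C@H]2CO)ccc1O | target

**Step count:** 8 steps in total. The longest linear sequence is 7 steps (steps 2 to 8, or step 1 followed by steps 3 to 8).

**Steps most likely to fail**

1. **Step 7.**
   - What may go wrong:
     - The palladium hydride may leave the alkene after β-hydride elimination toward C4–H, which erases the C4 stereocentre.
     - The enol may be released before re-insertion, which loses control at C3.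
     - Traces of sulfonic acid may ionise the vinylogous hemiacetal unit O1–C2=C3–CH2OH before coupling.
   - Fallback (known chemistry, same C2–aryl bond): it sets out from 11. Silylation (TBSCl, imidazole, DMF) would give the tert-butyldimethylsilyl ether F1. Addition of benzenesulfinic acid across the enol ether (CH2Cl2, rt), with the proton entering C3 anti to the C4 arylmethyl group, would give the 2-(phenylsulfonyl)oxolane F2. 5-Bromo-1,2,3-trimethoxybenzene would be turned with Mg into 3,4,5-trimethoxyphenylmagnesium bromide F3 and with ZnBr2 into 3,4,5-trimethoxyphenylzinc bromide F4. This reagent displaces the sulfonyl group of F2 through the ring B oxocarbenium ion, from the face anti to the C3 and C4 substituents, to give the bis-silyl ether F5. Excess TBAF removes both silyl groups, and the route is rejoined at 15.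

2. **Step 4.**
   - What may go wrong: the aluminium hydride may deprotonate the malonate-type C3–H, leaving an inert enolate, or it may also attack the ester carbonyl.
   - Fallback: it sets out from 7 and removes the second carbonyl before any reduction.
     - CF3CO2H in CH2Cl2 would cleave the tert-butyl ester to the lactone acid F6, which loses CO2 in refluxing toluene to give the (R)-β-arylmethyl-γ-butyrolactone F7.
     - i-Bu2AlH at −78 °C gives the lactol F8. MsCl/Et3N then gives, through the anomeric mesylate F9, the 2,3-dihydrofuran F10.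
     - Vilsmeier–Haack formylation (POCl3, DMF, 0 °C; aq NaOAc) at the enol ether β-carbon gives the 4,5-dihydrofuran-3-carbaldehyde F11.
     - NaBH4/CeCl3 in MeOH reduces this to 11, where the route is rejoined.

3. **Step 2.**
   - What may go wrong: direct displacement of chloride may compete with epoxide opening, which leads to the mirror-image cyclopropane and erodes enantiopurity. Lactonisation onto the hindered ester may also lag.
   - Fallback: it sets out from 4 and changes the order of bond formation. (R)-Glycidol with Tf2O and 2,6-lutidine would give (S)-glycidyl trifluoromethanesulfonate F12. The sodium enolate of 4 (NaH, THF) displaces the triflate directly. A second equivalent of NaH regenerates the carbanion, which opens the untouched epoxide 3-exo-tet with inversion, and lactonisation gives 5, where the route is rejoined. Because the first carbon–carbon bond now forms only at the sulfonate carbon, a single pathway is open, and the opposite spatial series of the three-carbon building block leads to the same enantiomer of 5.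

**Further compounds**
F1 | step 7 | tert-butyl({(4R)-4-[3-methoxy-4-(triisopropylsilyloxy)benzyl]-4,5-dihydrofuran-3-yl}methoxy)dimethylsilane | COc1cc(C[C@H]2COC=C2CO[Si](C)(C)C(C)(C)C)ccc1O[Si](C(C)C)(C(C)C)C(C)C
F2 | step 7 | 2-(phenylsulfonyl)oxolane with 3-(tert-butyldimethylsilyloxymethyl) cis to the 4-arylmethyl group (mixture at C2) | COc1cc(C[C@H]2COC(S(=O)(=O)c3ccccc3)[C@H]2CO[Si](C)(C)C(C)(C)C)ccc1O[Si](C(C)C)(C(C)C)C(C)C
F3 | step 7 | 3,4,5-trimethoxyphenylmagnesium bromide | COc1cc([Mg]Br)cc(OC)c1OC
F4 | step 7 | 3,4,5-trimethoxyphenylzinc bromide | COc1cc([Zn]Br)cc(OC)c1OC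
F5 | step 7 | (2S,3R,4R)-3-(tert-butyldimethylsilyloxymethyl)-4-[3-methoxy-4-(triisopropylsilyloxy)benzyl]-2-(3,4,5-trimethoxyphenyl)oxolane | COc1cc(C[C@H]2CO[C@H](c3cc(OC)c(OC)c(OC)c3)[C@H]2CO[Si](C)(C)C(C)(C)C)ccc1O[Si](C(C)C)(C(C)C)C(C)C
F6 | step 4 | (4R)-4-[3-methoxy-4-(triisopropylsilyloxy)benzyl]-2-oxooxolane-3-carboxylic acid | COc1cc(C[C@H]2COC(=O)C2C(=O)O)ccc1O[Si](C(C)C)(C(C)C)C(C)C
F7 | step 4 | (4R)-4-[3-methoxy-4-(triisopropylsilyloxy)benzyl]oxolan-2-one | COc1cc(C[C@H]2COC(=O)C2)ccc1O[Si](C(C)C)(C(C)C)C(C)C
F8 | step 4 | (4R)-4-[3-methoxy-4-(triisopropylsilyloxy)benzyl]oxolan-2-ol (mixture at C2) | COc1cc(C[C@H]2COC(O)C2)ccc1O[Si](C(C)C)(C(C)C)C(C)C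
F9 | step 4 | (4R)-4-[3-methoxy-4-(triisopropylsilyloxy)benzyl]oxolan-2-yl methanesulfonate (mixture at C2) | COc1cc(C[C@H]2COC(OS(C)(=O)=O)C2)ccc1O[Si](C(C)C)(C(C)C)C(C)C
F10 | step 4 | (3R)-3-[3-methoxy-4-(triisopropylsilyloxy)benzyl]-2,3-dihydrofuran | COc1cc(C[C@H]2COC=C2)ccc1O[Si](C(C)C)(C(C)C)C(C)C
F11 | step 4 | (4R)-4-[3-methoxy-4-(triisopropylsilyloxy)benzyl]-4,5-dihydrofuran-3-carbaldehyde | COc1cc(C[C@H]2COC=C2C=O)ccc1O[Si](C(C)C)(C(C)C)C(C)C
F12 | step 2 | (S)-glycidyl trifluoromethanesulfonate | O=S(=O)(OC[C@@H]1CO1)C(F)(F)F
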